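(The earlier runs and the new flask were generated by integration for an exercise; the scatter is artificial.)

Noon charges 0.400 M of G and midnight 0.0125 M, a factor of 32.0, and that is the number to watch.

| setting | Friday's | Sunday's | Saturday's | midnight | autumn | spring | dawn | noon |
|---|---|---|---|---|---|---|---|---|
| L | 0.35 M | 1.4 M | 0.50 M | 0.50 M | 0.50 M | 2.0 M | 0.50 M | 2.0 M |
| G | 10 mol% | 10 mol% | 8.9 mol% | 2.5 mol% | 3 mol% | 5 mol% | 10 mol% | 20 mol% |
| temperature | 65 °C | 85 °C | 65 °C | 100 °C | 100 °C | 70 °C | 70 °C | 85 °C |
| remark | run made earlier | run made earlier | run made earlier |  |  |  |  |  |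
| time |  |  |  | 2.0 min | 2.0 min | 2.0 min | 2.0 min | 2.0 min |

- Friday's (time / s: X / %, L / %): 10.0: 8.1, 87.3; 30.0: 16.8, 72.1; 50.0: 24.9, 59.8; 80.0: 32.2, 46.1
- Sunday's (time / s: X / %, L / %): 10.0: 51.6, 30.8; 20.0: 67.1, 11.0; 40.0: 73.7, 1.2
- Saturday's (time / s: X / %, L / %): 20.0: 16.0, 75.2; 40.0: 25.1, 61.9; 60.0: 30.6, 49.6; 80.0: 36.2, 40.7

(scatter of a reading: 0.5 percentage points)

- the numbers in the tables scatter with a standard deviation of 0.5 percentage points

* all flasks from highest to lowest amount of X, in percent of the L charged, at 2.0 min (midnight / autumn / spring / dawn / noon)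
* the same order at 12 s (midnight / autumn / spring / dawn / noon)
* the amount of X, in percent of the L charged of the flask you put first, at 2.0 min
* the amount of X, in percent of the L charged of the flask you put last, at 2.0 min

We keep the books on G, charged at 2.5 mol% to 20 mol% of L. First entry: we take it that each G meets an L and starts one chain, which books one X. Second entry: the chain goes on. Sunday's run reads 73.7% of X at 40.0 s on a loading of 10 mol%, so one G stands for about 7.37 X. We therefore carry c, the chain-end concentration, defined as the loading of G times the starting concentration of L.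

Third entry: L that no chain takes falls into the gap, the part of the charge that is neither L nor X. At the last reading, X against the gap is 2.94 in Sunday's run, with c at 0.140 M. In Saturday's run it is 1.57, with c at 0.0445 M. But Sunday's run is also warmer, 85 °C against 65 °C, so these readings do not separate c from temperature.

We still commit to ranking the flasks by c at 2.0 min: noon, then spring at 0.100 M, dawn at 0.0500 M, autumn at 0.0150 M, and midnight. Our rank carries no percentages.

The forecast gives noon > spring > dawn > autumn > midnight at 2.0 min, the same order as ours, and noon > autumn > midnight > spring > dawn at 12 s. It puts noon at 82% (73% to 90%) and midnight at 46% (35% to 70%), on this ground: “By 2 min nearly all L is consumed in the hot flasks, so selectivity decides.”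

The flasks give noon > spring > dawn > autumn > midnight at 2.0 min and noon > spring > autumn > dawn > midnight at 12 s.

    L → D (k = 0.00466 s⁻¹, Ea = 94.0 kJ mol⁻¹)
    L + E → X + E, rate k2*[E]*[L] (k = 0.203 L mol⁻¹ s⁻¹, Ea = 73.0 kJ mol⁻¹)
    2 L → J (k = 0.00315 L mol⁻¹ s⁻¹, Ea = 64.0 kJ mol⁻¹)
    L + G → E + X (k = 0.469 L mol⁻¹ s⁻¹, Ea = 55.0 kJ mol⁻¹)
    (constants at 70 °C)

Noon reaches 88.7%. Midnight reaches 21.5%, not the forecast's 46%, with 68.9% of the L charged standing as D. Midnight ends with E, the chain end, at 0.0125 M, which is its c. Its ratio of X to D, a selectivity factor, is 0.312, and at 100 °C we scale that ratio with c.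

The neighbour flask is midnight with 10 mol% of G. Its c is 0.0500 M, up by a factor of 4.00, so the ratio reckons to 1.25. That flask ends with X at 52.8% and D at 41.5%, a ratio of 1.27.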